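Numbering: ring C1 (CMe2), C2 (CBr), C3 (bears C7HCl–C8H2Br), C4, C5, C6 (CHBr).
Enabling feature: in the single six-membered ring, quaternary C1 separates the heteroatom-bearing carbons C2 and C6 (1,3), and C7 is again 1,3 to C2. The ring is therefore a masked 4-acetyl-2,2-dimethylcyclohexane-1,3-dione, and a keto ester blocked at C1 can enolise only at C5.
Retrosynthesis: C8–Br and C7–Cl go back to a C7–C8 epoxide and then to an α-bromo ketone; C2–Br and C6–Br go back to oxygen; finally the ring bonds C2–C3 and C4–C5 are cut.
Forward: the ring closes in step 1 from keto ester 1 and vinyl ketone 2 (all ten carbons). C7 is then marked as an enaminone, C6, C2 and C8 are brominated in that order, and C7/C8 are finished through the epoxide.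
Stereochemistry: C6 comes from an (R)-CBS reduction [(S)-alcohol] and Appel inversion [(R)-bromide]. C7 comes from a second (R)-CBS reduction [(R)-bromohydrin, (R)-epoxide] and inversion by chloride [(S)-chloride].
Key step: step 1

Remark: the C3=C7 bond of 6–8 is drawn E and enolate 4 is drawn Z. Neither geometry matters, because the push-pull alkene rotates easily and both double bonds disappear (steps 5 and 1).

Step 1
Reactants: 1 methyl 2,2-dimethyl-3-oxobutanoate; 2 but-3-en-2-one
Product: 5 4-acetyl-3-hydroxy-2,2-dimethylcyclohex-3-en-1-one (enol of the triketone), via C5 lithium enolate 3 (not isolated), via C3 lithium enolate of the Michael adduct 4 (not isolated)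
Conditions: LDA (1.05 equiv), THF, −78 °C; 2 (0.9 equiv, slow addition), −78 °C → rt, then 40 °C; 1 M HCl
Reagents that add atoms: none
Why: LDA takes a proton from C5, the only enolisable position of 1 because C1 is quaternary, and enolate 3 adds in Michael fashion to 2 (C4–C5 forms; any 1,2-adduct reverts on warming), which places the new enolate of 4 at C3 and nowhere else. C3 then attacks the ester carbonyl C2 in a Dieckmann-type acylation, a 6-(enolexo)-exo-trig closure that completes the only ring (C1–C6), and methoxide departs (C2–C3 forms). Methoxide deprotonates the new C2/C7 β-diketone, and this stabilised anion is the lowest point of the manifold, into which the reversible enolate and aldol equilibria drain. The closest known reaction type is the consecutive Michael–Claisen (Michael–Dieckmann) annulation of ketone or ester enolates with acrylates or vinyl ketones to cyclohexane-1,3-diones, which also accepts α,α-dimethyl esters as the internal electrophile. No stereocentre is created. The step needs 1,4- over 1,2-addition and C3-to-C2 acylation instead of C8-to-C6 aldol (Robinson) closure; the position-defined C3 enolate, the shielding of the C6 ketone by C1, the gem-dimethyl effect on ring closure and the slow addition of 2 as the limiting component secure this.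

Step 2
Reactants: 5 4-acetyl-3-hydroxy-2,2-dimethylcyclohex-3-en-1-one
Product: 6 (4E)-2,2-dimethyl-4-[1-(pyrrolidin-1-yl)ethylidene]cyclohexane-1,3-dione
Conditions: pyrrolidine (1.3 equiv), TsOH·H2O (5 mol %), 4 Å MS, toluene, 60 °C
Reagents that add atoms: pyrrolidine C1CCNC1
Why: Enaminone formation (condensation of a secondary amine with a β-diketone): pyrrolidine attacks the open acetyl carbonyl C7 and not C2, which is buried between quaternary C1 and C3, or the neopentyl-type C6 ketone, so nitrogen marks C7, O-2 remains the only oxygen of the former diketone that can later be exchanged for bromine (direct activation of the enol would favour the less hindered C7), and the acidic enol is gone before hydride is used.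

Step 3
Reactants: 6 (4E)-2,2-dimethyl-4-[1-(pyrrolidin-1-yl)ethylidene]cyclohexane-1,3-dione
Product: 7 (3S,6E)-3-hydroxy-2,2-dimethyl-6-[1-(pyrrolidin-1-yl)ethylidene]cyclohexan-1-one
Conditions: (R)-Me-CBS (15 mol %), BH3·SMe2 (1.2 equiv), THF, −20 → 0 °C; MeOH
Reagents that add atoms: none
Why: Corey–Bakshi–Shibata reduction: C6 is the only true ketone left (C2 is a hindered vinylogous amide), and the (R)-catalyst reads quaternary C1 as the large flank and methylene C5 as the small flank, as with tert-alkyl ketones and 2,2-disubstituted 1,3-diones, so hydride delivery should give the (S)-carbinol at C6.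

Step 4
Reactants: 7 (3S,6E)-3-hydroxy-2,2-dimethyl-6-[1-(pyrrolidin-1-yl)ethylidene]cyclohexan-1-one
Product: 8 (3R,6E)-3-bromo-2,2-dimethyl-6-[1-(pyrrolidin-1-yl)ethylidene]cyclohexan-1-one
Conditions: CBr4 (2 equiv), P(n-Oct)3 (2 equiv), toluene, 0 → 70 °C
Reagents that add atoms: tetrabromomethane BrC(Br)(Br)Br
Why: Appel bromination: bromide displaces the alkoxyphosphonium group at C6 by SN2 with inversion, (S)-alcohol to (R)-bromide, helped at this carbinol next to a quaternary carbon by the small trialkylphosphine and the flexible monocycle (leaving group axial, bromide entering equatorially), while the neutral, shielded vinylogous amide is left alone.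

Step 5
Reactants: 8 (3R,6E)-3-bromo-2,2-dimethyl-6-[1-(pyrrolidin-1-yl)ethylidene]cyclohexan-1-one
Product: 10 1-[(4R)-2,4-dibromo-3,3-dimethylcyclohex-1-en-1-yl]ethan-1-one, via β-bromovinyl iminium bromide 9 (not isolated)
Conditions: (COBr)2 (1.3 equiv), CH2Cl2, −20 °C → rt; then 10% aq citric acid, THF, rt
Reagents that add atoms: oxalyl bromide O=C(Br)C(=O)Br; water O
Why: Halo-iminium formation as in the second stage of a Vilsmeier–Haack–Arnold reaction: oxalyl bromide acylates the vinylogous amide oxygen O-2, bromide adds at C2 and expels CO, CO2 and bromide to give 9, and water then attacks the iminium carbon C7 under acidic conditions that keep the amine protonated, so bromine can only arrive at C2 because C7 is held by nitrogen, and C6 is not involved.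

Step 6
Reactants: 10 1-[(4R)-2,4-dibromo-3,3-dimethylcyclohex-1-en-1-yl]ethan-1-one
Product: 12 2-bromo-1-[(4R)-2,4-dibromo-3,3-dimethylcyclohex-1-en-1-yl]ethan-1-one, via 2-silyloxydiene 11 (not isolated)
Conditions: TMSOTf (1.3 equiv), Et3N (1.6 equiv), CH2Cl2, 0 °C; then NBS (1.05 equiv), THF, −78 → 0 °C; aq NaHCO3
Reagents that add atoms: N-bromosuccinimide O=C1CCC(=O)N1Br; trimethylsilyl trifluoromethanesulfonate C[Si](C)(C)OS(=O)(=O)C(F)(F)F (silyl group present only in 11)
Why: Silyl enol ether formation followed by electrophilic α-bromination: C8 is the only position from which the C7 ketone can enolise (C3 is sp2 and the γ-carbon C1 is quaternary), so 11 forms as a single 2-silyloxydiene and takes up one bromine from NBS at its terminal CH2.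

Step 7
Reactants: 12 2-bromo-1-[(4R)-2,4-dibromo-3,3-dimethylcyclohex-1-en-1-yl]ethan-1-one
Product: 14 (2R)-2-[(4R)-2,4-dibromo-3,3-dimethylcyclohex-1-en-1-yl]oxirane, via (1R)-bromohydrin 13 (not isolated)
Conditions: (R)-Me-CBS (15 mol %), BH3·SMe2 (0.8 equiv), THF, −20 °C; MeOH; then K2CO3 (2 equiv), MeOH, 0 °C → rt
Reagents that add atoms: none
Why: Corey–Bakshi–Shibata reduction of an α-bromo ketone followed by intramolecular Williamson closure: with the tetrasubstituted bromoalkenyl group as the large substituent and CH2Br as the small one, the (R)-catalyst should give the (1R)-bromohydrin under reagent control (C6 is remote), and the alkoxide displaces bromide at C8, so C7 keeps its configuration in the (R)-epoxide.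

Step 8
Reactants: 14 (2R)-2-[(4R)-2,4-dibromo-3,3-dimethylcyclohex-1-en-1-yl]oxirane
Product: 16 (2S)-2-chloro-2-[(4R)-2,4-dibromo-3,3-dimethylcyclohex-1-en-1-yl]ethan-1-ol, via O-trimethylsilyl chlorohydrin 15 (not isolated)
Conditions: TMSCl (1.5 equiv), CH2Cl2, −40 → 0 °C; then aq citric acid, THF, rt
Reagents that add atoms: chlorotrimethylsilane C[Si](C)(C)Cl
Why: Chlorinolysis of an alkenyl epoxide with a silyl chloride: silylation of the epoxide oxygen and backside attack of chloride at the allylic carbon C7, whose C–O bond overlaps with the C2=C3 π system, should give the (S)-chloride with inversion, SN2′ attack being shut off because C2 is fully substituted and flanked by C1, and mild acid then frees the C8 alcohol.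

Step 9
Reactants: 16 (2S)-2-chloro-2-[(4R)-2,4-dibromo-3,3-dimethylcyclohex-1-en-1-yl]ethan-1-ol
Product: 17 (4R)-2,4-dibromo-1-[(1S)-2-bromo-1-chloroethyl]-3,3-dimethylcyclohex-1-ene
Conditions: CBr4 (1.3 equiv), PPh3 (1.4 equiv), CH2Cl2, 0 °C
Reagents that add atoms: tetrabromomethane BrC(Br)(Br)Br
Why: Appel bromination of a primary alcohol: fast SN2 at C8 under neutral conditions avoids re-closure to the epoxide and does not touch the allylic chloride at C7, the secondary bromide at C6 or the vinyl bromide at C2, so both stereocentres pass unchanged into 17.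

Compound list
1 | methyl 2,2-dimethyl-3-oxobutanoate | COC(=O)C(C)(C)C(C)=O | starting material
2 | but-3-en-2-one | CC(=O)C=C | starting material
3 | lithium 4-methoxy-3,3-dimethyl-4-oxobut-1-en-2-olate (C5 enolate of 1) | COC(=O)C(C)(C)C(=C)[O-].[Li+] | intermediate
4 | lithium (2Z)-8-methoxy-7,7-dimethyl-6,8-dioxooct-2-en-2-olate (C3 enolate of the Michael adduct) | COC(=O)C(C)(C)C(=O)CC/C=C(/C)[O-].[Li+] | intermediate
5 | 4-acetyl-3-hydroxy-2,2-dimethylcyclohex-3-en-1-one | CC(=O)C1=C(O)C(C)(C)C(=O)CC1 | intermediate
6 | (4E)-2,2-dimethyl-4-[1-(pyrrolidin-1-yl)ethylidene]cyclohexane-1,3-dione | CC1(C)C(=O)/C(=C(\C)N2CCCC2)CCC1=O | intermediate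
7 | (3S,6E)-3-hydroxy-2,2-dimethyl-6-[1-(pyrrolidin-1-yl)ethylidene]cyclohexan-1-one | CC1(C)C(=O)/C(=C(\C)N2CCCC2)CC[C@@H]1O | intermediate
8 | (3R,6E)-3-bromo-2,2-dimethyl-6-[1-(pyrrolidin-1-yl)ethylidene]cyclohexan-1-one | CC1(C)C(=O)/C(=C(\C)N2CCCC2)CC[C@H]1Br | intermediate
9 | 1-{1-[(4R)-2,4-dibromo-3,3-dimethylcyclohex-1-en-1-yl]ethylidene}pyrrolidin-1-ium bromide | CC1(C)C(Br)=C(C(C)=[N+]2CCCC2)CC[C@H]1Br.[Br-] | intermediate
10 | 1-[(4R)-2,4-dibromo-3,3-dimethylcyclohex-1-en-1-yl]ethan-1-one | CC1(C)C(Br)=C(C(C)=O)CC[C@H]1Br | intermediate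
11 | ({1-[(4R)-2,4-dibromo-3,3-dimethylcyclohex-1-en-1-yl]ethenyl}oxy)trimethylsilane | CC1(C)C(Br)=C(C(=C)O[Si](C)(C)C)CC[C@H]1Br | intermediate
12 | 2-bromo-1-[(4R)-2,4-dibromo-3,3-dimethylcyclohex-1-en-1-yl]ethan-1-one | CC1(C)C(Br)=C(C(=O)CBr)CC[C@H]1Br | intermediate
13 | (1R)-2-bromo-1-[(4R)-2,4-dibromo-3,3-dimethylcyclohex-1-en-1-yl]ethan-1-ol | CC1(C)C(Br)=C([C@@H](O)CBr)CC[C@H]1Br | intermediate
14 | (2R)-2-[(4R)-2,4-dibromo-3,3-dimethylcyclohex-1-en-1-yl]oxirane | CC1(C)C(Br)=C([C@@H]2CO2)CC[C@H]1Br | intermediate
15 | {(2S)-2-chloro-2-[(4R)-2,4-dibromo-3,3-dimethylcyclohex-1-en-1-yl]ethoxy}trimethylsilane | CC1(C)C(Br)=C([C@H](Cl)CO[Si](C)(C)C)CC[C@H]1Br | intermediate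
16 | (2S)-2-chloro-2-[(4R)-2,4-dibromo-3,3-dimethylcyclohex-1-en-1-yl]ethan-1-ol | CC1(C)C(Br)=C([C@H](Cl)CO)CC[C@H]1Br | intermediate
17 | (4R)-2,4-dibromo-1-[(1S)-2-bromo-1-chloroethyl]-3,3-dimethylcyclohex-1-ene | CC1(C)C(Br)=C([C@H](Cl)CBr)CC[C@H]1Br | target

Total step count: 9
Longest linear sequence: 9 steps (1 → 17)

Steps most likely to fail

Step 4.
- What may go wrong: substitution at C6 is slow because the carbinol carbon adjoins quaternary C1. Elimination toward C5, methyl migration from C1 or ion-pair collapse with retention may overtake the SN2 path. The electron-rich enaminone may also be brominated at the temperature required.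
- Fallback: it sets out from 6 and comes back at 10. Oxalyl bromide in CH2Cl2 turns 6 into 1-[1-(2-bromo-3,3-dimethyl-4-oxocyclohex-1-en-1-yl)ethylidene]pyrrolidin-1-ium bromide F1. Aqueous citric acid hydrolyses this to 4-acetyl-3-bromo-2,2-dimethylcyclohex-3-en-1-one F2. Excess BH3·SMe2 with (R)-Me-CBS reduces both ketones to (1S)-3-bromo-4-[(1S)-1-hydroxyethyl]-2,2-dimethylcyclohex-3-en-1-ol F3, in which only the C6 configuration matters. MnO2 re-oxidises only the allylic C7 alcohol to 1-[(4S)-2-bromo-4-hydroxy-3,3-dimethylcyclohex-1-en-1-yl]ethan-1-one F4. ClCH2SO2Cl and pyridine give (1S)-4-acetyl-3-bromo-2,2-dimethylcyclohex-3-en-1-yl chloromethanesulfonate F5, and LiBr in DMF displaces the sulfonate with inversion to 10. The displacement then runs on an electron-poor bromo enone that disfavours cationic pathways, with a sulfonate leaving group and free bromide.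

Step 8.
- What may go wrong: chloride may enter at the less hindered primary carbon C8. Alternatively, partial ionisation of the C7–O bond may erode the configuration at C7.
- Fallback (no new compound, F0): it sets out from 13, isolated by leaving out the carbonate stage of step 7, and comes back at 17. Hexachloroacetone and PPh3 in CH2Cl2 at −20 °C convert the allylic alcohol directly into the chloride by an Appel-type SN2 displacement with inversion, (1R)-alcohol to (1S)-chloride. The C8 bromide is already in place, so steps 8 and 9 are not needed.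

Step 1.
- What may go wrong: enolates may oligomerise the vinyl ketone, 1,2-addition may not revert, or proton transfer may move the enolate to C8 and open the aldol closure onto C6.
- Fallback: it sets out from 1 and 2 and comes back at 5. TMSOTf and Et3N convert 1 into methyl 2,2-dimethyl-3-[(trimethylsilyl)oxy]but-3-enoate F6. A TiCl4-promoted Mukaiyama–Michael addition to 2 in CH2Cl2 at −78 °C forms C4–C5 without any free enolate and gives methyl 2,2-dimethyl-3,7-dioxooctanoate F7. KOtBu in THF then closes C2–C3 by Dieckmann condensation, driven by formation of the diketonate of 5.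

Further compounds
F1 | step 4 | 1-[1-(2-bromo-3,3-dimethyl-4-oxocyclohex-1-en-1-yl)ethylidene]pyrrolidin-1-ium bromide | CC1(C)C(Br)=C(C(C)=[N+]2CCCC2)CCC1=O.[Br-]
F2 | step 4 | 4-acetyl-3-bromo-2,2-dimethylcyclohex-3-en-1-one | CC(=O)C1=C(Br)C(C)(C)C(=O)CC1
F3 | step 4 | (1S)-3-bromo-4-[(1S)-1-hydroxyethyl]-2,2-dimethylcyclohex-3-en-1-ol | CC1(C)C(Br)=C([C@@H](O)C)CC[C@@H]1O
F4 | step 4 | 1-[(4S)-2-bromo-4-hydroxy-3,3-dimethylcyclohex-1-en-1-yl]ethan-1-one | CC1(C)C(Br)=C(C(C)=O)CC[C@@H]1O
F5 | step 4 | (1S)-4-acetyl-3-bromo-2,2-dimethylcyclohex-3-en-1-yl chloromethanesulfonate | CC1(C)C(Br)=C(C(C)=O)CC[C@@H]1OS(=O)(=O)CCl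
F0 | step 8 | none | none
F6 | step 1 | methyl 2,2-dimethyl-3-[(trimethylsilyl)oxy]but-3-enoate | COC(=O)C(C)(C)C(=C)O[Si](C)(C)C
F7 | step 1 | methyl 2,2-dimethyl-3,7-dioxooctanoate | COC(=O)C(C)(C)C(=O)CCCC(C)=O
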